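What interests me in this flask is the leftover: how much substrate still stands at the end, and to which hand the rest has gone.

left-handed substrate 0.10 M; partner 0.250 M (fed, over 4.0 h); free catalyst 2.0 mM; racemization catalyst 2.5 mM; added ligand 2.8 mM; right-handed substrate 0.10 M; time 15 d; the fed solution adds 0.25 times the starting volume

    partner + free catalyst + left-handed substrate → free catalyst + left-handed product (k1 = 81 M⁻² h⁻¹)
    partner + free catalyst + right-handed substrate → free catalyst + right-handed product (k2 = 39 M⁻² h⁻¹)
    racemization catalyst + added ligand ⇌ idle complex (K3 = 130 M⁻¹, k3 = 100 M⁻¹ h⁻¹)
    left-handed substrate + racemization catalyst ⇌ right-handed substrate + racemization catalyst, rate k4*[racemization catalyst]*[left-handed substrate] forward; the back reaction follows from the equilibrium constant (k4 = 5.9 M⁻¹ h⁻¹)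

* the state of affairs at 15 d: stopped, and by what, or still going (the partner has run out first / it is still moving / forward and back rates have come level / no working catalyst is left / all of the left-handed substrate has reacted)
* the left-handed product standing at 15 d, as a percentage of the left-handed substrate and right-handed substrate together charged
* the right-handed product standing at 15 d, as a percentage of the left-handed substrate and right-handed substrate together charged
* the right-handed substrate standing at 15 d, as a percentage of the left-handed substrate and right-handed substrate together charged

- free catalyst is single-handed; left-handed substrate and right-handed substrate are mirror images of each other, charged as a racemate, each of them at the stated concentration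
- every charge counts on the volume at the start, and the solution that is fed holds the whole dose
- the reaction counts as stopped when no species that holds the left-handed substrate and right-handed substrate together changes by six tenths of a point or more over the second half of the time
- run time (flask): 15 d

I turn the question round. The selectivity factor is 2.08: in a fully coupled racemate, racemization far ahead of coupling takes the left-handed share towards 67.5%, and racemization far behind coupling takes it towards an even split. Counting the diluted ligand with none of it bound, I reckon 77.4% of the racemization catalyst free. If all the substrate couples, partner falls from 125% of the substrate charge to 25.0%, a mean of 75.0%. The exchange number, the racemization rate over the pseudo-first-order coupling rate of the right-handed substrate at that mean partner, is 1.22.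

Solving both substrate balances to exhaustion at constant rates gives a left-handed share of 61.3%. To check the mean, I use the curve's ends instead: starting partner gives 59.1%, last partner 64.8%.

At last partner the number is 3.66, above one, so I treat the two substrates as one pool with the mean constant, second order with the partner, and run that pool from the start as a rough step for the early part. I reckon the pool's fraction at 16.7% at 7.50 d and 6.28% at 15 d. A stop would need a change below the stated mark; I reckon a fall of 10 percentage points. So I commit to: it is still moving, with left-handed product 57.4%, right-handed product 36.3% and, splitting the pool evenly, right-handed substrate 3.14%.

The forecast says it is still moving, with 57.8%, 35.4% and 3.8%, on the ground that “racemization therefore keeps feeding the faster-reacting left-handed substrate”.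

The flask gives it is still moving, with 58.0%, 35.2% and 3.75%. It has not come to rest. Left ten times as long, the left-handed product climbs a further 4.3 points to 62.3%, the right-handed product reaches 37.7%, the right-handed substrate 0%, and the partner goes from 25% to 20.0% of its charge.

The second flask is the same with 0.10 M of partner, below the substrate charge, so partner is the limiting reagent there. In that flask a mean partner of 25.0% of the substrate charge gives an exchange number of 3.66 and a share of 64.8%; this is a rough use of the balance, which I solved to exhaustion, while this partner covers 50.0% of the substrate. Spending its charge then promises 32.4% left-handed and 17.6% right-handed product. That flask gives 31.7% and 16.6%.

The numbers were drawn at random within sensible limits; the rest is arithmetic.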